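**Plan**

- The ring is numbered C1 (C=O), C2 (OH), C3 (icosyl), C4 (C=O), C5 (OMe), C6 (H). Only the oxygens at C1 and C5 alternate with the chain carbon C3. This is the pattern of a fatty-acyl tetraketide whose three ketone carbons become C3, C5 and C1 and whose ester-flanked methylene becomes C2.
- Retrosynthesis removes the C2 hydroxyl (epoxide isomerisation, epoxidation) and the C4 oxygen (para-oxidation of a phenol), restores a carboxyl at C2 and cuts the ring bond C2–C3 (aldol). It then cuts the bond between the chain ketone carbon and its neighbouring methylene (acylation of a C6 diketo ester trianion by the C21 ester).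
- Forward, the open C27 chain is joined first and the single carbocycle closes by aldol aromatisation. O-methylation, decarboxylation, para-oxidation and hydroxylation at C2 follow.
- The target has no stereocentre. The centres of the aldol adduct and of the racemic epoxide are erased by aromatisation and by isomerisation.

Key step: step 4

Remark: the β-polycarbonyl intermediates are drawn as keto tautomers although they exist largely as enols, and the LiN(iPr)2 and Mg(OMe)2 solutions and (KSO3)2NO are taken as purchased reagents.

**Route**

Step 1
Reactants: 1 henicosanoic acid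
Product: 2 methyl henicosanoate
Conditions: MeOH, H2SO4 (cat.), reflux
Reagents that add atoms: methanol, CO
Why: Fischer esterification of an unhindered fatty acid in excess methanol should go to completion and provides the acyl donor for the chain extension.

Step 2
Reactants: 3 dehydroacetic acid
Product: 4 methyl 3,5-dioxohexanoate
Conditions: Mg(OMe)2 (2 equiv), MeOH, reflux; then cold aq. HCl
Reagents that add atoms: magnesium methoxide, [Mg+2].[O-]C.[O-]C; methanol, CO
Why: Methoxide opens the pyranone lactone and removes the 3-acetyl group by retro-Claisen cleavage, while the magnesium chelate of the diketo ester prevents recyclisation (lactone methanolysis with deacetylation).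

Step 3
Reactants: 4 methyl 3,5-dioxohexanoate; 2 methyl henicosanoate
Product: 6 methyl 3,5,7-trioxoheptacosanoate, via trilithio methyl 3,5-dioxohexanoate 5 (not isolated)
Conditions: LiN(iPr)2 (3.1 equiv per 4), THF, 0 °C; then 2 (0.5 equiv per 4), 0 °C to rt; cold aq. HCl
Reagents that add atoms: none
Why: Claisen-type acylation of a polyanion: the last-formed, most basic carbanion at the terminal methyl of the trianion attacks the ester, and the second equivalent of trianion deprotonates the new triketo ester so that no further addition occurs.

Step 4
Reactants: 6 methyl 3,5,7-trioxoheptacosanoate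
Product: 8 methyl 2,4-dihydroxy-6-icosylbenzoate, via cyclic aldol adduct 7 (not isolated)
Conditions: Cs2CO3 (2 equiv), MeOH–THF, 0 °C to rt; then HCl in MeOH to pH 2, rt
Reagents that add atoms: none
Why: Carbonate in methanol converts the triketo ester into its polyenolate, and the carbon between the ester and the C3 ketone adds to the remote C7 ketone, forming the C2–C7 bond and the cyclohexane ring of adduct 7. Acidification removes one molecule of water by β-elimination of the tertiary carbinol, and double enolisation of the resulting cyclohexenedione gives arene 8. The closest known reaction type is the biomimetic aldol cyclisation of 3,5,7-triketo esters to β-resorcylates. The one ring closes in the 6-(enolexo)-exo-trig mode, and the two centres of 7 need no control because both become sp2 carbons. The step needs aldol closure to win over Claisen closure onto the ester (acylphloroglucinol) and over lactonisation to a 4-hydroxy-2-pyranone. The methyl ester is the poorest electrophile of the chain, carbonate at room temperature does not drive acyl substitution, and the C8 methylene is too weakly acidic to start the alternative aldol onto C3.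

Step 5
Reactants: 8 methyl 2,4-dihydroxy-6-icosylbenzoate
Product: 9 methyl 2-hydroxy-6-icosyl-4-methoxybenzoate
Conditions: MeI (1.1 equiv), K2CO3 (1.1 equiv), acetone, rt
Reagents that add atoms: iodomethane, CI
Why: Williamson methylation should occur only at the 4-hydroxyl, which is the more acidic and unchelated phenol, because the 2-hydroxyl is held in a hydrogen bond to the ester carbonyl.

Step 6
Reactants: 9 methyl 2-hydroxy-6-icosyl-4-methoxybenzoate
Product: 11 3-icosyl-5-methoxyphenol, via 2-hydroxy-6-icosyl-4-methoxybenzoic acid 10 (not isolated)
Conditions: KOH, ethylene glycol–H2O, 130 °C; then aq. HCl to pH 1, 100 °C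
Reagents that add atoms: none
Why: Saponification of the hindered salicylate is followed by protodecarboxylation, since the electron-rich ortho-hydroxy, para-methoxy acid is protonated at the ipso carbon and loses CO2 on heating in acid.

Step 7
Reactants: 11 3-icosyl-5-methoxyphenol
Product: 12 2-icosyl-6-methoxy-1,4-benzoquinone
Conditions: (KSO3)2NO (2.5 equiv), aq. KH2PO4, THF–acetone, rt
Reagents that add atoms: potassium nitrosodisulfonate, [K+].[K+].[O]N(S(=O)(=O)[O-])S(=O)(=O)[O-]
Why: Teuber oxidation: the phenoxyl radical is captured at its free para position by a second nitroxyl and loses imidodisulfonate to give the para-quinone, as is usual for 5-alkyl-3-methoxyphenols.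

Step 8
Reactants: 12 2-icosyl-6-methoxy-1,4-benzoquinone
Product: 13 1-icosyl-3-methoxy-7-oxabicyclo[4.1.0]hept-3-ene-2,5-dione (racemic)
Conditions: t-BuOOH (1.2 equiv), DBU (0.1 equiv), CH2Cl2, 0 °C
Reagents that add atoms: tert-butyl hydroperoxide, CC(C)(C)OO
Why: Weitz–Scheffer epoxidation: the peroxide anion adds to the unsubstituted carbon of the alkyl-bearing C=C, which is β to the more electrophilic cross-conjugated carbonyl, while the methoxy-bearing C=C is a deactivated vinylogous ester; the cis ring fusion is the only one possible and the epoxide forms as a racemate.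

Step 9
Reactants: 13 1-icosyl-3-methoxy-7-oxabicyclo[4.1.0]hept-3-ene-2,5-dione
Product: 14 Irisoquin-D (2-hydroxy-3-icosyl-5-methoxy-1,4-benzoquinone)
Conditions: conc. H2SO4 on SiO2, CH2Cl2, rt
Reagents that add atoms: none
Why: Acid-promoted isomerisation of an epoxyquinone to a hydroxyquinone (as for 2-alkyl-2,3-epoxynaphthoquinones): the C–O bond at the quaternary carbon breaks and the only α-hydrogen, on the oxygen-bearing CH, is lost, so the hydroxyl can only end up next to the icosyl group.

**Compound list**

1 | henicosanoic acid | CCCCCCCCCCCCCCCCCCCCC(=O)O | starting material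
2 | methyl henicosanoate | CCCCCCCCCCCCCCCCCCCCC(=O)OC | intermediate
3 | dehydroacetic acid | CC(=O)C1=C(O)C=C(C)OC1=O | starting material
4 | methyl 3,5-dioxohexanoate | CC(=O)CC(=O)CC(=O)OC | intermediate
5 | trilithio methyl 3,5-dioxohexanoate (trianion at C2, C4 and C6; not isolated) | [Li+].[Li+].[Li+].[CH2-]C(=O)[CH-]C(=O)[CH-]C(=O)OC | intermediate
6 | methyl 3,5,7-trioxoheptacosanoate | CCCCCCCCCCCCCCCCCCCCC(=O)CC(=O)CC(=O)CC(=O)OC | intermediate
7 | methyl 2-hydroxy-2-icosyl-4,6-dioxocyclohexane-1-carboxylate (cyclic aldol adduct, mixture of diastereomers, not isolated) | CCCCCCCCCCCCCCCCCCCCC1(O)CC(=O)CC(=O)C1C(=O)OC | intermediate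
8 | methyl 2,4-dihydroxy-6-icosylbenzoate | CCCCCCCCCCCCCCCCCCCCc1cc(O)cc(O)c1C(=O)OC | intermediate
9 | methyl 2-hydroxy-6-icosyl-4-methoxybenzoate | CCCCCCCCCCCCCCCCCCCCc1cc(OC)cc(O)c1C(=O)OC | intermediate
10 | 2-hydroxy-6-icosyl-4-methoxybenzoic acid (not isolated) | CCCCCCCCCCCCCCCCCCCCc1cc(OC)cc(O)c1C(=O)O | intermediate
11 | 3-icosyl-5-methoxyphenol | CCCCCCCCCCCCCCCCCCCCc1cc(OC)cc(O)c1 | intermediate
12 | 2-icosyl-6-methoxy-1,4-benzoquinone | CCCCCCCCCCCCCCCCCCCCC1=CC(=O)C=C(OC)C1=O | intermediate
13 | 1-icosyl-3-methoxy-7-oxabicyclo[4.1.0]hept-3-ene-2,5-dione (racemic, cis-fused; one enantiomer drawn) | CCCCCCCCCCCCCCCCCCCC[C@@]12O[C@@H]1C(=O)C=C(OC)C2=O | intermediate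
14 | Irisoquin-D, 2-hydroxy-3-icosyl-5-methoxy-1,4-benzoquinone | CCCCCCCCCCCCCCCCCCCCC1=C(O)C(=O)C=C(OC)C1=O | target

**Step count**

Total steps: 9. Longest linear sequence: 8 steps (from 1 through steps 1 and 3 to 9; the branch from 3 through steps 2 to 9 is equally long).

**Steps most likely to fail**

Step 3. The trianion may act as a base toward the enolisable fatty ester, or be quenched by the product, so that terminal acylation stalls; the triketo ester may also cyclise during work-up.
- The fallback sets out from 2 and comes back at 6.
- Ester 2 would be converted with MeNHOMe·HCl and iPrMgCl (THF, −10 °C) into N-methoxy-N-methylhenicosanamide F1.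
- Separately, commercial 2,2,6-trimethyl-4H-1,3-dioxin-4-one would be deprotonated with LiN(SiMe3)2 (THF, −78 °C) and C-acetylated with acetyl chloride to give 2,2-dimethyl-6-(2-oxopropyl)-4H-1,3-dioxin-4-one F2.
- The dianion of F2 (LiN(iPr)2, 2.2 equiv, THF, −78 °C) would be acylated at its terminal methyl by F1 to give 6-(2,4-dioxotetracosyl)-2,2-dimethyl-4H-1,3-dioxin-4-one F3.
- Heating F3 with methanol in toluene at 110 °C should expel acetone and trap the acylketene as triketo ester 6.

Step 4. Claisen closure onto the ester or lactonisation to the pyranone may compete with the aldol mode.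
- The fallback sets out from 2, by way of the diketo-dioxinone F3 described above, and comes back at 8.
- With the ester carbonyl locked in the dioxinone ring, Et3N in CH2Cl2 at rt should close the same ring bond by aldol addition of the dioxinone α-carbon to the chain ketone and dehydration.
- This would give 7-hydroxy-5-icosyl-2,2-dimethyl-4H-1,3-benzodioxin-4-one F4.
- Methanolysis of F4 (K2CO3, MeOH, rt) should release acetone and give resorcylate 8.

Step 8. The peroxide may attack the methoxy-bearing carbon with loss of methoxide, or the base may degrade the sensitive benzoquinone and its epoxide.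
- The fallback sets out from 12 and comes back at 14, bypassing 13 and step 9.
- Thiele–Winter acetoxylation of 12 (Ac2O, BF3·OEt2, rt) should add acetate at the free carbon next to the icosyl group and give 3-icosyl-5-methoxybenzene-1,2,4-triyl triacetate F5.
- Deacetylation of F5 (K2CO3, MeOH under argon), then admission of air and acidification, should let the freed hydroxyhydroquinone autoxidise to 14.

**Further compounds**

F1 | step 3 | N-methoxy-N-methylhenicosanamide | CCCCCCCCCCCCCCCCCCCCC(=O)N(C)OC
F2 | step 3 | 2,2-dimethyl-6-(2-oxopropyl)-4H-1,3-dioxin-4-one | CC(=O)CC1=CC(=O)OC(C)(C)O1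
F3 | step 3 | 6-(2,4-dioxotetracosyl)-2,2-dimethyl-4H-1,3-dioxin-4-one | CCCCCCCCCCCCCCCCCCCCC(=O)CC(=O)CC1=CC(=O)OC(C)(C)O1
F4 | step 4 | 7-hydroxy-5-icosyl-2,2-dimethyl-4H-1,3-benzodioxin-4-one | CCCCCCCCCCCCCCCCCCCCc1cc(O)cc2OC(C)(C)OC(=O)c12
F5 | step 8 | 3-icosyl-5-methoxybenzene-1,2,4-triyl triacetate | CCCCCCCCCCCCCCCCCCCCc1c(OC(C)=O)c(OC(C)=O)cc(OC)c1OC(C)=O
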